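- If partner consumes starting material one for one, ln[starting material] falls in step with [partner] times time, so work in logarithms. Here are the flasks, the earlier runs and the questions.

common to all: starting material 0.33 M

|  | partner | protic impurity | capture agent | remark | time |
|---|---|---|---|---|---|
| zeta | 0.51 equiv | 6.6 mM | 6.6 mM | run made earlier |  |
| alpha | 2.4 equiv | 6.6 mM | 6.6 mM | run made earlier |  |
| violet | 0.450 equiv | 6.60 mM | 6.60 mM |  | 6.0 min |
| amber | 1.80 equiv | 6.60 mM | 6.60 mM |  | 4.0 min |

| run | time / min | target / % | starting material / % |
|---|---|---|---|
| zeta | 0.417 | 1.1 | 96.3 |
| zeta | 0.833 | 2.3 | 93.2 |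
| zeta | 1.33 | 4.2 | 90.4 |
| zeta | 1.50 | 5.2 | 89.1 |
| zeta | 2.00 | 8.0 | 87.2 |
| zeta | 2.50 | 10.1 | 85.6 |
| zeta | 3.00 | 12.2 | 82.9 |
| alpha | 0.250 | 1.5 | 89.4 |
| alpha | 0.333 | 1.2 | 86.6 |
| alpha | 0.500 | 4.3 | 81.2 |
| alpha | 0.833 | 9.4 | 72.6 |
| alpha | 1.33 | 18.6 | 61.7 |
| alpha | 2.00 | 30.6 | 50.7 |
| alpha | 3.00 | 45.6 | 38.8 |

(each reading ± 0.3 percentage points)

* the winner by amount of target, in percent of the starting material charged; "neither" if no more than 2 percentage points parts them (violet / amber / neither)
* how much target is there at the end, in percent of the starting material charged: violet
* how much target is there at the end, in percent of the starting material charged: amber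

- Take the last reading of each run, and count [partner] in equivalents as the charge less half of the starting material lost by then. The fall of ln[starting material] per minute and per equivalent is 0.147 /min in zeta and 0.151 /min in alpha, although their partner charges stand 4.71-fold apart.
- Carry the mean, 0.149 /min, as the loss constant: the pseudo-first-order rate of starting material per equivalent of mean free partner.
- Hold partner at its charge in amber, and this first pass reckons 65.8 % of the starting material gone. Take half of that off the charge, reckon again, and 41.6 % stays.
- Do the same for violet: the first pass reckons 33.1 % gone, and the second leaves 77.6 %.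
- The last readings of both runs show more starting material lost than target formed , so define the lag as the missing material divided by the reckoned loss rate at that reading. Alpha reads 1.51 min and zeta reads 1.17 min.
- Commit with the mean lag, 1.34 min: amber reaches 48.3 % of target and violet 19.0 %.
- Reforge the weak link, that mean, by giving each flask the lag of its nearest run. Amber with alpha's lag gives 47.0 %, and violet with zeta's gives 19.4 %, so my winner is amber.
- The forecast names amber, with 20.3 % for violet and 48 % for amber; its reasoning opens with “the starting material lost exceeds the target formed”. Both its numbers are higher than mine, but the order of the flasks is the same.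
- The flask gives amber, with 20.4 % in violet and 47.6 % in amber, so the forecast stands on all three counts.

    open intermediate → target (k = 0.0160 /s)
    partner + protic impurity → quenched reagent (k = 1.90 /M/s)
    starting material + partner ⇌ open intermediate (K = 2.10 /M, k = 0.00980 /M/s)
    open intermediate + capture agent → trapped intermediate (k = 0.0560 /M/s)

- The loss constant left 41.6 % of starting material in amber and 77.6 % in violet; the flasks hold 42.0 % and 76.6 %. The partner charge is the main reason that violet trails: run with amber's equivalents and still for its own 6.0 min, violet gives 62.4 % of target instead of 20.4 %.
- Now take a neighbouring flask, which is amber with 3.10 equiv of partner. The same two passes leave 20.3 % of the starting material, and the computed flask leaves 21.9 %, with 66.2 % of target.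

The readings were generated by integration with constants of no real substance.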